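**Plan**

- Numbering (target): ring A is C1 (quaternary; second prenyl group and lactone carbonyl C7), C2 (bridging ketone), C3 (quaternary; lactone oxygen O8 and isobutyryl), C4 (CMe2), C5 (CH–prenyl), C6 (CH2).
- Enabling feature: C3 is the enol carbon of a 5-acylfuran-2,4-dione (between the C2 ketone and the isobutyryl carbonyl, on O8). C1 of that furanone ring (C1–C2–C3–O8–C7) carries the arm C6–C5–C4, so a tertiary cation at C4 lies exactly one six-membered ring (ring A) away from C3.
- Retrosynthesis: (a) C1 prenyl alkene back to allyl (cross-metathesis); (b) C3–C4 (cation/enol closure of ring A); (c) O8–C7 (acyl transfer out of a δ-lactone that ties C7 to the C4 oxygen) and C3–C(isobutyryl) (aldol, oxidation); (d) C1–allyl and C1–C2 (allylation and aldol on that δ-lactone); (e) the two C4–CH3 bonds and C5–prenyl (Grignard addition; auxiliary alkylation of a glutarate).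
- Forward order: glutarate chain → δ-lactone (O–C4–C5–C6–C1–C7) → furanone ring by translactonisation → ring A (bicyclo[3.2.1] core) → allyl-to-prenyl exchange.
- Stereochemistry: C5 from enolate alkylation on (R)-4-benzyloxazolidin-2-one; C1 from 1,3-trans allylation of the δ-lactone enolate relative to C5; C3 is dictated by C1, because the new bond can only form on the tethered face of the furanone.

Key step: step 12

Remark: the key-step precursor is drawn as the C2 enol; the tautomer enolised toward the isobutyryl group is chemically equivalent. Centres that are erased later are carried as mixtures and are flagged in the names.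

**Step 1**
Reactants: 1 5-tert-butoxy-5-oxopentanoic acid (mono-tert-butyl glutarate); 2 (R)-4-benzyloxazolidin-2-one
Product: 4 tert-butyl 5-[(4R)-4-benzyl-2-oxo-1,3-oxazolidin-3-yl]-5-oxopentanoate, via mixed pivalic anhydride 3 (not isolated)
Conditions: t-BuCOCl, Et3N, THF, −20 °C; then 2, LiCl, −20 °C → rt
Reagents that add atoms: none
Why: N-acylation of the oxazolidinone by a mixed pivalic anhydride (LiCl/Et3N activation) occurs at the unhindered glutaryl carbonyl, the tert-butyl ester is inert, and no stereocentre is formed.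

**Step 2**
Reactants: 4 tert-butyl 5-[(4R)-4-benzyl-2-oxo-1,3-oxazolidin-3-yl]-5-oxopentanoate; 5 prenyl bromide (1-bromo-3-methylbut-2-ene)
Product: 7 tert-butyl (4S)-4-{[(4R)-4-benzyl-2-oxo-1,3-oxazolidin-3-yl]carbonyl}-7-methyloct-6-enoate, via sodium Z-enolate 6 (not isolated)
Conditions: NaN(SiMe3)2, THF, −78 °C; then 5, −78 → −40 °C
Reagents that add atoms: none
Why: Auxiliary-controlled enolate alkylation (Evans alkylation): the chelated Z-enolate should be attacked by the allylic bromide on the face away from the benzyl group of the (R)-auxiliary, setting the future C5 as (S) in this compound, while the far less acidic ester α-CH2 stays untouched.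

**Step 3**
Reactants: 7 tert-butyl (4S)-4-{[(4R)-4-benzyl-2-oxo-1,3-oxazolidin-3-yl]carbonyl}-7-methyloct-6-enoate
Product: 8 5-tert-butyl 1-methyl (2S)-2-(3-methylbut-2-en-1-yl)pentanedioate
Conditions: MeMgBr (1.3 equiv), MeOH, 0 °C
Reagents that add atoms: methanol, CO
Why: Transesterification of the imide at its exocyclic carbonyl by MeOMgBr formed in the flask should release the recoverable auxiliary 2 without epimerising the α-centre and without touching the tert-butyl ester.

**Step 4**
Reactants: 8 5-tert-butyl 1-methyl (2S)-2-(3-methylbut-2-en-1-yl)pentanedioate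
Product: 10 tert-butyl (4S)-4-(2-hydroxypropan-2-yl)-7-methyloct-6-enoate, via methyl ketone 9 (not isolated)
Conditions: MeMgBr (2.3 equiv), THF, −20 → 0 °C
Reagents that add atoms: methylmagnesium bromide, C[Mg]Br
Why: Double Grignard addition to the methyl ester through ketone 9 installs both C4 methyl groups and the C4 oxygen; the hindered tert-butyl ester reacts far more slowly at 0 °C, and any ketone lost to enolisation returns as ketone, not as racemised alcohol.

**Step 5**
Reactants: 10 tert-butyl (4S)-4-(2-hydroxypropan-2-yl)-7-methyloct-6-enoate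
Product: 11 (5S)-6,6-dimethyl-5-(3-methylbut-2-en-1-yl)oxan-2-one
Conditions: KOt-Bu (0.1 equiv), THF, 0 °C → rt
Reagents that add atoms: none
Why: Alkoxide-catalysed intramolecular transesterification (6-exo-trig lactonisation, helped by the gem-dimethyl group) expels tert-butoxide as chain carrier and gives the δ-lactone that masks the tertiary alcohol and will relay C5 to C1.

**Step 6**
Reactants: 11 (5S)-6,6-dimethyl-5-(3-methylbut-2-en-1-yl)oxan-2-one; 12 (tert-butyldimethylsilyloxy)acetaldehyde
Product: 14 (5R)-3-[2-(tert-butyldimethylsilyloxy)-1-hydroxyethyl]-6,6-dimethyl-5-(3-methylbut-2-en-1-yl)oxan-2-one (mixture at C3 and at the carbinol carbon), via lithium enolate 13 (not isolated)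
Conditions: LiN(i-Pr)2 (1.1 equiv), THF, −78 °C; then 12, −78 °C
Reagents that add atoms: none
Why: Lithium enolate aldol addition forms the C1–C2 bond, and both new centres are irrelevant because the carbinol is oxidised in step 7 and C1 is re-enolised in step 8.

**Step 7**
Reactants: 14 (5R)-3-[2-(tert-butyldimethylsilyloxy)-1-hydroxyethyl]-6,6-dimethyl-5-(3-methylbut-2-en-1-yl)oxan-2-one
Product: 15 (5R)-3-[(tert-butyldimethylsilyloxy)acetyl]-6,6-dimethyl-5-(3-methylbut-2-en-1-yl)oxan-2-one (C3 epimers and enol form)
Conditions: Dess–Martin periodinane, CH2Cl2, 0 °C → rt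
Reagents that add atoms: none
Why: Dess–Martin oxidation of the secondary alcohol should give the β-keto lactone under neutral conditions that spare the silyl ether and the trisubstituted alkene.

**Step 8**
Reactants: 15 (5R)-3-[(tert-butyldimethylsilyloxy)acetyl]-6,6-dimethyl-5-(3-methylbut-2-en-1-yl)oxan-2-one; 16 allyl methyl carbonate
Product: 17 (3R,5R)-3-allyl-3-[(tert-butyldimethylsilyloxy)acetyl]-6,6-dimethyl-5-(3-methylbut-2-en-1-yl)oxan-2-one
Conditions: 16, Pd(PPh3)4 (5 mol %), THF, rt
Reagents that add atoms: none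
Why: Tsuji–Trost allylation of a β-keto lactone under neutral conditions (methoxide from the carbonate deprotonates 15); the planar C1 enolate of the sofa-shaped lactone should be attacked anti to the C5 prenyl group, which next to the gem-dimethyl carbon sits pseudo-axially and screens its own face, giving the 1,3-trans quaternary centre C1 (R).

**Step 9**
Reactants: 17 (3R,5R)-3-allyl-3-[(tert-butyldimethylsilyloxy)acetyl]-6,6-dimethyl-5-(3-methylbut-2-en-1-yl)oxan-2-one; 18 isobutyraldehyde (2-methylpropanal)
Product: 20 (3R,5R)-3-allyl-3-[2-(tert-butyldimethylsilyloxy)-3-hydroxy-4-methylpentanoyl]-6,6-dimethyl-5-(3-methylbut-2-en-1-yl)oxan-2-one (mixture at the two side-chain centres), via lithium enolate 19 (not isolated)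
Conditions: LiN(i-Pr)2 (1.1 equiv), THF, −78 °C; then 18, −78 °C, cold quench
Reagents that add atoms: none
Why: Kinetic deprotonation at the only enolisable position (the silyloxy-bearing CH2 that becomes C3) and aldol addition attach the isobutyryl carbon; the cold quench keeps the aldolate from attacking the lactone carbonyl, and both new centres are erased in steps 10 and 12.

**Step 10**
Reactants: 20 (3R,5R)-3-allyl-3-[2-(tert-butyldimethylsilyloxy)-3-hydroxy-4-methylpentanoyl]-6,6-dimethyl-5-(3-methylbut-2-en-1-yl)oxan-2-one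
Product: 21 (3R,5R)-3-allyl-3-[2-(tert-butyldimethylsilyloxy)-4-methyl-3-oxopentanoyl]-6,6-dimethyl-5-(3-methylbut-2-en-1-yl)oxan-2-one (side-chain epimers and enol forms)
Conditions: Dess–Martin periodinane, CH2Cl2, 0 °C → rt
Reagents that add atoms: none
Why: Dess–Martin oxidation of the only hydroxyl group should give the 2-silyloxy-1,3-diketone without affecting alkenes, lactone or silyl ether.

**Step 11**
Reactants: 21 (3R,5R)-3-allyl-3-[2-(tert-butyldimethylsilyloxy)-4-methyl-3-oxopentanoyl]-6,6-dimethyl-5-(3-methylbut-2-en-1-yl)oxan-2-one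
Product: 23 (3R)-3-allyl-4-hydroxy-3-[(2R)-2-(2-hydroxypropan-2-yl)-5-methylhex-4-en-1-yl]-5-(2-methylpropanoyl)furan-2(3H)-one, via desilylated hydroxy diketone 22 (not isolated)
Conditions: Bu4NF, AcOH, THF, 0 °C → rt, under argon
Reagents that add atoms: none
Why: Fluoride removes the silyl group and the freed C3 hydroxyl attacks the lactone carbonyl C7 in a 5-exo-trig acyl transfer (translactonisation) that expels the tertiary C4 alkoxide; the transfer is driven by formation of the conjugated enol of the 5-acylfuran-2,4-dione, and C1 and C5 are not touched.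

**Step 12**
Reactants: 23 (3R)-3-allyl-4-hydroxy-3-[(2R)-2-(2-hydroxypropan-2-yl)-5-methylhex-4-en-1-yl]-5-(2-methylpropanoyl)furan-2(3H)-one
Product: 24 (1R,3R,5R)-1-allyl-4,4-dimethyl-3-(3-methylbut-2-en-1-yl)-5-(2-methylpropanoyl)-6-oxabicyclo[3.2.1]octane-7,8-dione
Conditions: Bi(OTf)3 (10 mol %), MeNO2, rt → 50 °C
Reagents that add atoms: none
Why: Bi(OTf)3 (with the trace TfOH it releases) ionises the tertiary C4–OH to the C4 carbocation, which is captured by C3, the central enol carbon of the 2-acyloxy-1,3-diketone, and loss of the enol proton gives the non-enolisable bridged trione (SN1 C-alkylation of a 1,3-dicarbonyl). The closest known reaction types are the metal-triflate-catalysed alkylation of 1,3-dicarbonyl compounds with ionisable alcohols and the acid-mediated cation–enol cyclisations that close polyprenylated acylphloroglucinol cores. Ring A closes in a 6-(enolendo)-exo-tet mode, with the C2=C3 enol inside the new six-membered ring and C4 as the electrophilic terminus, through a chair that becomes the carbocycle of the bicyclo[3.2.1] skeleton. The new C3 stereocentre is controlled by C1: the C6–C5–C4 arm can reach C3 only across the furanone face from which it leaves C1, so C1 (R) enforces C3 (R) in the ring-A numbering and no C3 epimer can form. The step needs C- rather than O-capture and closure before elimination: capture by the C2 enol oxygen would give a tertiary alkyl enol ether that re-ionises under the same acid and funnels to the C–C bonded product, while the C1 allyl group and the C5 prenyl alkene could reach C4 only through strained small rings or non-stabilised cations. The trans C1/C5 relationship set in step 8 lets the chair transition state carry the C5 prenyl group equatorially, away from the lactone bridge.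

**Step 13**
Reactants: 24 (1R,3R,5R)-1-allyl-4,4-dimethyl-3-(3-methylbut-2-en-1-yl)-5-(2-methylpropanoyl)-6-oxabicyclo[3.2.1]octane-7,8-dione; 25 2-methylbut-2-ene
Product: 26 (1R,3R,5R)-4,4-dimethyl-1,3-bis(3-methylbut-2-en-1-yl)-5-(2-methylpropanoyl)-6-oxabicyclo[3.2.1]octane-7,8-dione (CNP0231965.1)
Conditions: 25 (large excess), second-generation Grubbs catalyst (5 mol %), CH2Cl2, 40 °C
Reagents that add atoms: none
Why: Olefin cross-metathesis of the monosubstituted allyl alkene with excess 2-methylbut-2-ene should convert allyl into prenyl with loss of propene; the C5 prenyl group exchanges degenerately and no stereocentre is involved.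

**Compound list**

1 | 5-tert-butoxy-5-oxopentanoic acid | CC(C)(C)OC(=O)CCCC(=O)O | starting material
2 | (R)-4-benzyloxazolidin-2-one | O=C1N[C@H](Cc2ccccc2)CO1 | starting material
3 | mixed pivalic anhydride of 1 (formed in the flask) | CC(C)(C)OC(=O)CCCC(=O)OC(=O)C(C)(C)C | intermediate
4 | tert-butyl 5-[(4R)-4-benzyl-2-oxo-1,3-oxazolidin-3-yl]-5-oxopentanoate | CC(C)(C)OC(=O)CCCC(=O)N1[C@H](Cc2ccccc2)COC1=O | intermediate
5 | prenyl bromide (1-bromo-3-methylbut-2-ene) | CC(C)=CCBr | starting material
6 | sodium Z-enolate of 4 (formed in the flask) | CC(C)(C)OC(=O)CC/C=C(\O[Na])N1[C@H](Cc2ccccc2)COC1=O | intermediate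
7 | tert-butyl (4S)-4-{[(4R)-4-benzyl-2-oxo-1,3-oxazolidin-3-yl]carbonyl}-7-methyloct-6-enoate | CC(C)=CC[C@H](CCC(=O)OC(C)(C)C)C(=O)N1[C@H](Cc2ccccc2)COC1=O | intermediate
8 | 5-tert-butyl 1-methyl (2S)-2-(3-methylbut-2-en-1-yl)pentanedioate | CC(C)=CC[C@H](CCC(=O)OC(C)(C)C)C(=O)OC | intermediate
9 | tert-butyl (4S)-4-acetyl-7-methyloct-6-enoate (formed in the flask) | CC(C)=CC[C@H](CCC(=O)OC(C)(C)C)C(C)=O | intermediate
10 | tert-butyl (4S)-4-(2-hydroxypropan-2-yl)-7-methyloct-6-enoate | CC(C)=CC[C@H](CCC(=O)OC(C)(C)C)C(C)(C)O | intermediate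
11 | (5S)-6,6-dimethyl-5-(3-methylbut-2-en-1-yl)oxan-2-one | CC(C)=CC[C@@H]1CCC(=O)OC1(C)C | intermediate
12 | (tert-butyldimethylsilyloxy)acetaldehyde | CC(C)(C)[Si](C)(C)OCC=O | starting material
13 | lithium enolate of 11 (formed in the flask) | CC(C)=CC[C@@H]1CC=C(O[Li])OC1(C)C | intermediate
14 | (5R)-3-[2-(tert-butyldimethylsilyloxy)-1-hydroxyethyl]-6,6-dimethyl-5-(3-methylbut-2-en-1-yl)oxan-2-one, mixture at C3 and the carbinol carbon | CC(C)=CC[C@@H]1CC(C(O)CO[Si](C)(C)C(C)(C)C)C(=O)OC1(C)C | intermediate
15 | (5R)-3-[(tert-butyldimethylsilyloxy)acetyl]-6,6-dimethyl-5-(3-methylbut-2-en-1-yl)oxan-2-one, C3 epimers | CC(C)=CC[C@@H]1CC(C(=O)CO[Si](C)(C)C(C)(C)C)C(=O)OC1(C)C | intermediate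
16 | allyl methyl carbonate | COC(=O)OCC=C | starting material
17 | (3R,5R)-3-allyl-3-[(tert-butyldimethylsilyloxy)acetyl]-6,6-dimethyl-5-(3-methylbut-2-en-1-yl)oxan-2-one | CC(C)=CC[C@@H]1C[C@](CC=C)(C(=O)CO[Si](C)(C)C(C)(C)C)C(=O)OC1(C)C | intermediate
18 | isobutyraldehyde (2-methylpropanal) | CC(C)C=O | starting material
19 | lithium enolate of 17 (formed in the flask, enolate geometry not defined) | CC(C)=CC[C@@H]1C[C@](CC=C)(C(O[Li])=CO[Si](C)(C)C(C)(C)C)C(=O)OC1(C)C | intermediate
20 | (3R,5R)-3-allyl-3-[2-(tert-butyldimethylsilyloxy)-3-hydroxy-4-methylpentanoyl]-6,6-dimethyl-5-(3-methylbut-2-en-1-yl)oxan-2-one, mixture at the two side-chain centres | CC(C)=CC[C@@H]1C[C@](CC=C)(C(=O)C(O[Si](C)(C)C(C)(C)C)C(O)C(C)C)C(=O)OC1(C)C | intermediate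
21 | (3R,5R)-3-allyl-3-[2-(tert-butyldimethylsilyloxy)-4-methyl-3-oxopentanoyl]-6,6-dimethyl-5-(3-methylbut-2-en-1-yl)oxan-2-one, side-chain epimers | CC(C)=CC[C@@H]1C[C@](CC=C)(C(=O)C(O[Si](C)(C)C(C)(C)C)C(=O)C(C)C)C(=O)OC1(C)C | intermediate
22 | (3R,5R)-3-allyl-3-(2-hydroxy-4-methyl-3-oxopentanoyl)-6,6-dimethyl-5-(3-methylbut-2-en-1-yl)oxan-2-one (formed in the flask) | CC(C)=CC[C@@H]1C[C@](CC=C)(C(=O)C(O)C(=O)C(C)C)C(=O)OC1(C)C | intermediate
23 | (3R)-3-allyl-4-hydroxy-3-[(2R)-2-(2-hydroxypropan-2-yl)-5-methylhex-4-en-1-yl]-5-(2-methylpropanoyl)furan-2(3H)-one | CC(C)=CC[C@@H](C(C)(C)O)C[C@@]1(CC=C)C(=O)OC(C(=O)C(C)C)=C1O | intermediate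
24 | (1R,3R,5R)-1-allyl-4,4-dimethyl-3-(3-methylbut-2-en-1-yl)-5-(2-methylpropanoyl)-6-oxabicyclo[3.2.1]octane-7,8-dione | CC(C)=CC[C@@H]1C[C@@]2(CC=C)C(=O)O[C@](C(=O)C(C)C)(C2=O)C1(C)C | intermediate
25 | 2-methylbut-2-ene | CC=C(C)C | starting material
26 | (1R,3R,5R)-4,4-dimethyl-1,3-bis(3-methylbut-2-en-1-yl)-5-(2-methylpropanoyl)-6-oxabicyclo[3.2.1]octane-7,8-dione | CC(C)=CC[C@@H]1C[C@@]2(CC=C(C)C)C(=O)O[C@](C(=O)C(C)C)(C2=O)C1(C)C | target

**Step count and risks**

Total step count: 13. Longest linear sequence: 13 steps (1 → 26); the route is fully linear and the other starting materials enter as single building blocks.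

Steps most likely to fail:

1. Step 12. The C4 cation may lose a proton or take a hydride from C5 faster than the hindered, weakly nucleophilic C3 captures it, so that olefinic or C5-scrambled material builds up instead of the bicycle. The fallback sets out from 23 and pairs a pre-formed nucleophile with a pre-formed leaving group. The acidic enol would be silylated (t-BuMe2SiCl, imidazole, DMF) to the enol silyl ether F1. The tertiary alcohol would then be converted with Cl3CCN and catalytic DBU into the tertiary trichloroacetimidate F2. Ionisation of F2 with catalytic Me3SiOTf in CH2Cl2 at −78 °C lets the cation meet a far more nucleophilic silyl enol ether in an aprotic medium that cannot protonate the alkenes (Lewis-acid tert-alkylation of a silyl enol ether). Loss of the silyl group rejoins the route at 24.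

2. Step 8. Facial discrimination on the planar, stabilised enolate may be poor because the controlling C5 centre is 1,3-remote, which would give both C1 epimers. The fallback sets out from 15 and adds catalyst control. O-acylation with allyl chloroformate and Et3N should give the allyl enol carbonate F3. Decarboxylative allylation of F3 with Pd2(dba)3 and the N,N'-(trans-cyclohexane-1,2-diyl)bis(2-diphenylphosphinobenzamide) ligand, in the antipode that reinforces the ring bias, would deliver the allyl group within a chiral ion pair and rejoin the route at 17.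

3. Step 11. After silyl loss the electron-rich enediol may be oxidised by adventitious oxygen, or acyl transfer onto the hindered C7 carbonyl may stall or run through the isobutyryl enol oxygen. The fallback sets out from 17 and moves the lactone before the diketone exists. Desilylation (Bu4NF, AcOH) gives the hydroxy ketone F4, whose only hydroxyl should translactonise to the 3,3-disubstituted furan-2,4-dione F5. Aldol addition of its dianion (LiN(SiMe3)2, 2.2 equiv, −78 °C) to 18 gives the carbinol F6, and Dess–Martin oxidation rejoins the route at 23.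

**Further compounds**

F1 | step 12 | (3R)-3-allyl-4-(tert-butyldimethylsilyloxy)-3-[(2R)-2-(2-hydroxypropan-2-yl)-5-methylhex-4-en-1-yl]-5-(2-methylpropanoyl)furan-2(3H)-one | CC(C)=CC[C@@H](C(C)(C)O)C[C@@]1(CC=C)C(=O)OC(C(=O)C(C)C)=C1O[Si](C)(C)C(C)(C)C
F2 | step 12 | tertiary 2,2,2-trichloroacetimidate of F1 | CC(C)=CC[C@@H](C(C)(C)OC(=N)C(Cl)(Cl)Cl)C[C@@]1(CC=C)C(=O)OC(C(=O)C(C)C)=C1O[Si](C)(C)C(C)(C)C
F3 | step 8 | allyl 2-(tert-butyldimethylsilyloxy)-1-[(5R)-6,6-dimethyl-5-(3-methylbut-2-en-1-yl)-2-oxooxan-3-ylidene]ethyl carbonate (enol carbonate of 15, geometry not defined) | CC(C)=CC[C@@H]1CC(=C(CO[Si](C)(C)C(C)(C)C)OC(=O)OCC=C)C(=O)OC1(C)C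
F4 | step 11 | (3R,5R)-3-allyl-3-(hydroxyacetyl)-6,6-dimethyl-5-(3-methylbut-2-en-1-yl)oxan-2-one | CC(C)=CC[C@@H]1C[C@](CC=C)(C(=O)CO)C(=O)OC1(C)C
F5 | step 11 | (3R)-3-allyl-3-[(2R)-2-(2-hydroxypropan-2-yl)-5-methylhex-4-en-1-yl]furan-2,4(3H,5H)-dione | CC(C)=CC[C@@H](C(C)(C)O)C[C@@]1(CC=C)C(=O)OCC1=O
F6 | step 11 | (3R)-3-allyl-5-(1-hydroxy-2-methylpropyl)-3-[(2R)-2-(2-hydroxypropan-2-yl)-5-methylhex-4-en-1-yl]furan-2,4(3H,5H)-dione, mixture at C5 and the carbinol carbon | CC(C)=CC[C@@H](C(C)(C)O)C[C@@]1(CC=C)C(=O)OC(C(O)C(C)C)C1=O
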